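**Overview**

- Numbering: ring carbons C1–C11 in the order of the target SMILES; C15 is the CH2O carbon on C1. TBS = tert-butyldimethylsilyl, Ts = p-toluenesulfonyl.
- Feature: C1 and C6–C11 form a tricyclene. Without the cyclopropane bond C8–C10 they are a norbornane (bridgeheads C6 and C9; bridges C1, C7–C8 and C10–C11) in which C8 and the endo C10–H both sit on C9, as C2 and C6–H do in camphor.
- Disconnections: C8–C10 by carbene 1,3-C–H insertion from a C8 tosylhydrazone salt; C6–C11 by SmI2 ketyl–enone closure; C9–C10 by enolate alkylation with (S)-lactate triflate (exo-CH3, endo-H at C10); C1–C6 and C7–C8–C9 by Pauson–Khand reaction of a pantolactone-derived 1,7-enyne.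
- A C15–O–C3 lactol bridge fixes C1 in the Pauson–Khand step. As its silyl acetal it shields the C15 face of C9 in the alkylation, stays on through the key step, and is opened at the end by fluoride and NaBH4.
- Ring order: oxolane, then ring A with the cyclopentenone, then the norbornane, then the cyclopropane; the acetates go on last through a C3,C4 orthoacetate.

Key step: step 16

Remark: the hemiacetal carbon C15 of 10, 11, 12 and 26 and the orthoester carbon of 28 and 29 are expected as mixtures that converge later, so their SMILES leave these centres open.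

Step 1
Reactants: 1 (R)-pantolactone
Product: 2 O-TBS-(R)-pantolactone
Conditions: TBSCl, imidazole, DMF, rt
Reagents that add atoms: tert-butyldimethylsilyl chloride, CC(C)(C)[Si](C)(C)Cl
Why: Silyl ether formation on the secondary alcohol is routine, leaves the C4 stereocentre of the chiral pool untouched, and installs a bulky non-chelating group that later steers the carbonyl addition of step 6.

Step 2
Reactants: 2 O-TBS-(R)-pantolactone
Product: 3 (2R)-2-(TBS-oxy)-4-hydroxy-N-methoxy-N,3,3-trimethylbutanamide
Conditions: MeNH(OMe)·HCl, AlMe3, CH2Cl2, 0 °C to rt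
Reagents that add atoms: N,O-dimethylhydroxylamine hydrochloride, CNOC.Cl
Why: Weinreb aminolysis of the lactone by the aluminium amide opens the ring at the acyl carbon and frees the neopentyl C6 alcohol without touching C4.

Step 3
Reactants: 3 (2R)-2-(TBS-oxy)-4-hydroxy-N-methoxy-N,3,3-trimethylbutanamide
Product: 4 (2R)-2-(TBS-oxy)-N-methoxy-N,3,3-trimethyl-4-oxobutanamide
Conditions: Dess–Martin periodinane, CH2Cl2, 0 °C to rt
Reagents that add atoms: none
Why: Dess–Martin oxidation of the primary alcohol gives an aldehyde with no α-hydrogen, which cannot epimerise, and is run at once so that the hydroxy amide does not close back to the lactone.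

Step 4
Reactants: 4 (2R)-2-(TBS-oxy)-N-methoxy-N,3,3-trimethyl-4-oxobutanamide
Product: 5 (2R)-2-(TBS-oxy)-N-methoxy-N,3,3-trimethylpent-4-ynamide
Conditions: Ohira–Bestmann reagent, K2CO3, MeOH, 0 °C to rt
Reagents that add atoms: dimethyl (1-diazo-2-oxopropyl)phosphonate, COP(=O)(OC)C(=[N+]=[N-])C(C)=O
Why: Seyferth–Gilbert homologation turns the aldehyde into the terminal alkyne C6≡C7 under carbonate conditions that the Weinreb amide and the silyl ether tolerate.

Step 5
Reactants: 5 (2R)-2-(TBS-oxy)-N-methoxy-N,3,3-trimethylpent-4-ynamide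
Product: 6 (2R)-2-(TBS-oxy)-3,3-dimethylpent-4-ynal
Conditions: iBu2AlH, THF, −78 °C
Reagents that add atoms: none
Why: Hydride reduction of a Weinreb amide stops at the chelated tetrahedral stage and releases the C3 aldehyde on work-up.

Step 6
Reactants: 6 (2R)-2-(TBS-oxy)-3,3-dimethylpent-4-ynal; 7 ethyl 2-(bromomethyl)prop-2-enoate
Product: 9 (5S)-5-[(1R)-1-(TBS-oxy)-2,2-dimethylbut-3-ynyl]-3-methylideneoxolan-2-one, via hydroxy ester 8 (not isolated)
Conditions: Zn dust, THF/sat. aq NH4Cl, 0 °C to rt; then PPTS (cat.), CH2Cl2, rt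
Reagents that add atoms: none
Why: Zinc Barbier addition of the 2-(ethoxycarbonyl)allyl unit followed by lactonisation is the standard route to α-methylene butyrolactones, and Felkin–Anh attack anti to the non-chelating C4–OTBS group should set C3 as (S), the 3,4-anti relation that becomes the ring-cis diol.

Step 7
Reactants: 9 (5S)-5-[(1R)-1-(TBS-oxy)-2,2-dimethylbut-3-ynyl]-3-methylideneoxolan-2-one
Product: 10 (5S)-5-[(1R)-1-(TBS-oxy)-2,2-dimethylbut-3-ynyl]-3-methylideneoxolan-2-ol
Conditions: iBu2AlH (1.1 equiv), CH2Cl2, −78 °C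
Reagents that add atoms: none
Why: Half-reduction of a lactone to the lactol with one equivalent of hydride at low temperature is routine, and 1,2-addition is the normal course for α-methylene lactones.

Step 8
Reactants: 10 (5S)-5-[(1R)-1-(TBS-oxy)-2,2-dimethylbut-3-ynyl]-3-methylideneoxolan-2-ol
Product: 12 tricyclic enone lactol (ring A fused at C1–C6 to the C6=C7–C8(=O)–C9H2 cyclopentenone; C15H(OH)–O–C3 bridge; C4–OTBS), via alkyne hexacarbonyldicobalt complex 11 (not isolated)
Conditions: Co2(CO)8, toluene, rt; then DMSO, 50 °C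
Reagents that add atoms: dicobalt octacarbonyl, [Co].[Co].[C-]#[O+].[C-]#[O+].[C-]#[O+].[C-]#[O+].[C-]#[O+].[C-]#[O+].[C-]#[O+].[C-]#[O+]
Why: The intramolecular Pauson–Khand reaction of the 1,7-enyne forms C1–C6 and C7–C8–C9 at once, and the quaternary C1 can only arise with C6 cis to C4 on the oxolane because the three-carbon C4–C6 link must bridge C3 and C1.

Step 9
Reactants: 12 tricyclic enone lactol
Product: 13 tricyclic enone silyl acetal (C15–OTBS trans to the C4–C6 bridge and cis to C9)
Conditions: TBSCl, imidazole, DMF, rt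
Reagents that add atoms: tert-butyldimethylsilyl chloride, CC(C)(C)[Si](C)(C)Cl
Why: The hemiacetal equilibrates through its open form and should be silylated as the less hindered epimer with the oxygen trans to the C4–C6 bridge, since the other epimer presses on the axial C5 methyl group.

Step 10
Reactants: 13 tricyclic enone silyl acetal; 14 ethyl (2S)-2-(trifluoromethylsulfonyloxy)propanoate
Product: 16 C9-alkylated enone ester with (S)-C10, via lithium dienolate 15 (not isolated)
Conditions: LiN(iPr)2, THF, −78 °C; then 14, DMPU, −78 to −40 °C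
Reagents that add atoms: none
Why: Kinetic deprotonation can only occur at C9, and SN2 alkylation of the lithium dienolate by the α-triflyloxy ester with inversion gives (S)-C10, while the electrophile should enter C9 anti to the C15 silyloxy group that lies under this carbon.

Step 11
Reactants: 16 C9-alkylated enone ester
Product: 17 allylic alcohol diol (C8–OH, C11H2–OH)
Conditions: iBu2AlH (excess), CH2Cl2, −78 to 0 °C
Reagents that add atoms: none
Why: Hydride reduction takes the ester to the primary alcohol and the enone by 1,2-addition to the allylic alcohol, whose C8 configuration does not matter because it is oxidised back in the next step.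

Step 12
Reactants: 17 allylic alcohol diol
Product: 18 enone aldehyde (C8 ketone, C11 aldehyde)
Conditions: Dess–Martin periodinane, pyridine, CH2Cl2, 0 °C
Reagents that add atoms: none
Why: Dess–Martin oxidation restores the enone and forms the C11 aldehyde under buffered conditions that should not epimerise C9 or C10; the 1,4-keto aldehyde is used crude.

Step 13
Reactants: 18 enone aldehyde
Product: 19 norbornan-8-one with endo C11–OH
Conditions: SmI2, HMPA, tBuOH, THF, −78 to 0 °C
Reagents that add atoms: none
Why: SmI2 ketyl–olefin cyclisation adds the C11 ketyl 5-exo to the enone β-carbon C6 on the face fixed by C9 and so closes the norbornane, and the samarium-bound oxygen should take the endo position over C7 because the exo position would eclipse the quaternary C5 next to C6.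

Step 14
Reactants: 19 norbornan-8-one with endo C11–OH
Product: 20 norbornan-8-one C11 TBS ether
Conditions: TBSOTf, 2,6-lutidine, CH2Cl2, −78 to 0 °C
Reagents that add atoms: tert-butyldimethylsilyl trifluoromethanesulfonate, CC(C)(C)[Si](C)(C)OS(=O)(=O)C(F)(F)F
Why: Silylation of the hindered secondary alcohol with the silyl triflate is routine, and the hindered base keeps the silyl acetal and the ketone intact.

Step 15
Reactants: 20 norbornan-8-one C11 TBS ether; 21 p-toluenesulfonyl hydrazide
Product: 22 C8 tosylhydrazone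
Conditions: 4 Å molecular sieves, THF, 60 °C
Reagents that add atoms: none
Why: Hydrazone condensation of the strained C8 ketone should proceed as it does for camphor, and no acid is added so that the silyl acetal survives.

Step 16
Reactants: 22 C8 tosylhydrazone
Product: 25 oxa-bridged nortricyclane tris-TBS ether, via sodium tosylhydrazonide 23 (not isolated), via C8 diazoalkane 24 (not isolated)
Conditions: NaH, THF, 0 °C to rt; then diglyme, 150 °C
Reagents that add atoms: none
Why: Heating the dry sodium salt 23 expels sodium p-toluenesulfinate to give the C8 diazoalkane 24, which loses N2 to a singlet C8 carbene that inserts into the endo C10–H bond in a concerted three-centre process with retention at C10. The closest known case is the aprotic Bamford–Stevens pyrolysis of the sodium salt of camphor tosylhydrazone to tricyclene. The cyclopropane C8–C9–C10 is the only ring formed, and it is closed by joining C8 to C10 across the bridgehead C9 in a transannular 1,3-insertion. Both new stereocentres are fixed by the cage: C8 can reach C10 only from the endo side, so its hydrogen ends exo, and C10 keeps the exo methyl group set in step 10 because the endo hydrogen is the one replaced. The step needs insertion to beat the 1,2-hydrogen shift from C7 and any attack on oxygen. The rigid norbornane holds the tertiary endo C10–H directly under the carbene centre while the C7–H bonds are poorly aligned with its empty orbital, the medium is aprotic, and the C11 and C15 oxygens carry bulky silyl groups, with O3 tied back in the oxolane and the C15 silyloxy group lying on the far side of C9.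

Step 17
Reactants: 25 oxa-bridged nortricyclane tris-TBS ether
Product: 26 tricyclene lactol triol (C15 hemiacetal, C4–OH, C11–OH)
Conditions: Bu4NF, THF, 60 °C
Reagents that add atoms: none
Why: Fluoride desilylation cleaves the two silyl ethers and the silyl acetal and so uncovers the C15 lactol under conditions that do not touch the cyclopropane.

Step 18
Reactants: 26 tricyclene lactol triol
Product: 27 tetraol (C15, C3, C4, C11 hydroxyls)
Conditions: NaBH4, MeOH, 0 °C
Reagents that add atoms: none
Why: Borohydride reduction of the lactol through its open hydroxy aldehyde form gives the C15 primary alcohol and frees the C3 hydroxyl.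

Step 19
Reactants: 27 tetraol
Product: 29 C3,C4 cyclic methyl orthoacetate C15,C11-diacetate, via cyclic orthoacetate diol 28 (not isolated)
Conditions: MeC(OMe)3, PPTS (cat.), CH2Cl2, rt; then Ac2O, Et3N, DMAP, 40 °C
Reagents that add atoms: trimethyl orthoacetate, CC(OC)(OC)OC; acetic anhydride, CC(=O)OC(C)=O
Why: Orthoester exchange forms the five-membered cyclic orthoacetate on the cis C3,C4-diol, the only pair that can close a small ring, and DMAP-catalysed acetylation then esterifies the primary C15 and the hindered C11 hydroxyl groups.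

Step 20
Reactants: 29 C3,C4 cyclic methyl orthoacetate C15,C11-diacetate
Product: 30 CNP0197219.1
Conditions: AcOH/H2O (4:1), rt
Reagents that add atoms: water, O
Why: Mild acid hydrolysis of a cyclic orthoester goes through the dioxolanylium ion and its hemiorthoester, which opens to the axial ester, and C3–O is the axial bond of ring A (syn-axial to C15), so the acetate should end on C3 and the hindered C4 hydroxyl stays free.

**Compound list**

1 | (R)-pantolactone | CC1(C)COC(=O)[C@@H]1O | starting material
2 | O-TBS-(R)-pantolactone, (3R)-3-(tert-butyldimethylsilyloxy)-4,4-dimethyloxolan-2-one | CC1(C)COC(=O)[C@@H]1O[Si](C)(C)C(C)(C)C | intermediate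
3 | (2R)-2-(TBS-oxy)-4-hydroxy-N-methoxy-N,3,3-trimethylbutanamide | OCC(C)(C)[C@@H](O[Si](C)(C)C(C)(C)C)C(=O)N(C)OC | intermediate
4 | (2R)-2-(TBS-oxy)-N-methoxy-N,3,3-trimethyl-4-oxobutanamide | O=CC(C)(C)[C@@H](O[Si](C)(C)C(C)(C)C)C(=O)N(C)OC | intermediate
5 | (2R)-2-(TBS-oxy)-N-methoxy-N,3,3-trimethylpent-4-ynamide | C#CC(C)(C)[C@@H](O[Si](C)(C)C(C)(C)C)C(=O)N(C)OC | intermediate
6 | (2R)-2-(TBS-oxy)-3,3-dimethylpent-4-ynal | C#CC(C)(C)[C@@H](O[Si](C)(C)C(C)(C)C)C=O | intermediate
7 | ethyl 2-(bromomethyl)prop-2-enoate | C=C(CBr)C(=O)OCC | starting material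
8 | hydroxy ester, ethyl (4S,5R)-5-(TBS-oxy)-4-hydroxy-6,6-dimethyl-2-methylideneoct-7-ynoate | C#CC(C)(C)[C@@H](O[Si](C)(C)C(C)(C)C)[C@@H](O)CC(=C)C(=O)OCC | intermediate
9 | (5S)-5-[(1R)-1-(TBS-oxy)-2,2-dimethylbut-3-ynyl]-3-methylideneoxolan-2-one | C#CC(C)(C)[C@@H](O[Si](C)(C)C(C)(C)C)[C@@H]1CC(=C)C(=O)O1 | intermediate
10 | (5S)-5-[(1R)-1-(TBS-oxy)-2,2-dimethylbut-3-ynyl]-3-methylideneoxolan-2-ol | C#CC(C)(C)[C@@H](O[Si](C)(C)C(C)(C)C)[C@@H]1CC(=C)C(O)O1 | intermediate
11 | alkyne hexacarbonyldicobalt complex of 10 | C12[Co]3(=C=O)(=C=O)(=C=O)[Co]1(=C=O)(=C=O)(=C=O)C23C(C)(C)[C@@H](O[Si](C)(C)C(C)(C)C)[C@@H]4CC(=C)C(O)O4 | intermediate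
12 | tricyclic enone lactol (C1, C3, C4 as in the target; C15 hemiacetal) | OC(O3)[C@]12C[C@H]3[C@H](O[Si](C)(C)C(C)(C)C)C(C)(C)C1=CC(=O)C2 | intermediate
13 | tricyclic enone silyl acetal (C15–OTBS trans to the C4–C6 bridge) | CC(C)(C)[Si](C)(C)O[C@@H](O3)[C@]12C[C@H]3[C@H](O[Si](C)(C)C(C)(C)C)C(C)(C)C1=CC(=O)C2 | intermediate
14 | ethyl (2S)-2-(trifluoromethylsulfonyloxy)propanoate | CCOC(=O)[C@H](C)OS(=O)(=O)C(F)(F)F | starting material
15 | lithium dienolate of 13 | CC(C)(C)[Si](C)(C)O[C@@H](O3)[C@]12C[C@H]3[C@H](O[Si](C)(C)C(C)(C)C)C(C)(C)C1=CC([O-])=C2.[Li+] | intermediate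
16 | C9-alkylated enone ester, (S)-C10 | CC(C)(C)[Si](C)(C)O[C@@H](O3)[C@]12C[C@H]3[C@H](O[Si](C)(C)C(C)(C)C)C(C)(C)C1=CC(=O)[C@H]2[C@H](C)C(=O)OCC | intermediate
17 | allylic alcohol diol (C8 epimers) | CC(C)(C)[Si](C)(C)O[C@@H](O3)[C@]12C[C@H]3[C@H](O[Si](C)(C)C(C)(C)C)C(C)(C)C1=CC(O)[C@H]2[C@H](C)CO | intermediate
18 | enone aldehyde | CC(C)(C)[Si](C)(C)O[C@@H](O3)[C@]12C[C@H]3[C@H](O[Si](C)(C)C(C)(C)C)C(C)(C)C1=CC(=O)[C@H]2[C@H](C)C=O | intermediate
19 | norbornan-8-one, endo C11–OH, exo C10–CH3 | CC(C)(C)[Si](C)(C)O[C@@H](O3)[C@]12C[C@H]3[C@H](O[Si](C)(C)C(C)(C)C)C(C)(C)[C@]14CC(=O)[C@H]2[C@H](C)[C@H]4O | intermediate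
20 | norbornan-8-one C11 TBS ether | CC(C)(C)[Si](C)(C)O[C@@H](O3)[C@]12C[C@H]3[C@H](O[Si](C)(C)C(C)(C)C)C(C)(C)[C@]14CC(=O)[C@H]2[C@H](C)[C@H]4O[Si](C)(C)C(C)(C)C | intermediate
21 | p-toluenesulfonyl hydrazide | Cc1ccc(cc1)S(=O)(=O)NN | starting material
22 | C8 tosylhydrazone (key-step precursor) | CC(C)(C)[Si](C)(C)O[C@@H](O3)[C@]12C[C@H]3[C@H](O[Si](C)(C)C(C)(C)C)C(C)(C)[C@]14CC(=NNS(=O)(=O)c5ccc(C)cc5)[C@H]2[C@H](C)[C@H]4O[Si](C)(C)C(C)(C)C | intermediate
23 | sodium tosylhydrazonide of 22 | CC(C)(C)[Si](C)(C)O[C@@H](O3)[C@]12C[C@H]3[C@H](O[Si](C)(C)C(C)(C)C)C(C)(C)[C@]14CC(=N[N-]S(=O)(=O)c5ccc(C)cc5)[C@H]2[C@H](C)[C@H]4O[Si](C)(C)C(C)(C)C.[Na+] | intermediate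
24 | C8 diazoalkane | CC(C)(C)[Si](C)(C)O[C@@H](O3)[C@]12C[C@H]3[C@H](O[Si](C)(C)C(C)(C)C)C(C)(C)[C@]14CC(=[N+]=[N-])[C@H]2[C@H](C)[C@H]4O[Si](C)(C)C(C)(C)C | intermediate
25 | oxa-bridged nortricyclane tris-TBS ether (key-step product) | CC(C)(C)[Si](C)(C)O[C@@H](O3)[C@]12C[C@H]3[C@H](O[Si](C)(C)C(C)(C)C)C(C)(C)[C@]14C[C@@H]5[C@H]2[C@]5(C)[C@H]4O[Si](C)(C)C(C)(C)C | intermediate
26 | tricyclene lactol triol | OC(O3)[C@]12C[C@H]3[C@H](O)C(C)(C)[C@]14C[C@@H]5[C@H]2[C@]5(C)[C@H]4O | intermediate
27 | tetraol | OC[C@]12C[C@H](O)[C@H](O)C(C)(C)[C@]13C[C@@H]1[C@H]2[C@]1(C)[C@H]3O | intermediate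
28 | C3,C4 cyclic methyl orthoacetate diol | OC[C@]12C[C@@H]4OC(C)(OC)O[C@@H]4C(C)(C)[C@]13C[C@@H]1[C@H]2[C@]1(C)[C@H]3O | intermediate
29 | C3,C4 cyclic methyl orthoacetate C15,C11-diacetate | CC(=O)OC[C@]12C[C@@H]4OC(C)(OC)O[C@@H]4C(C)(C)[C@]13C[C@@H]1[C@H]2[C@]1(C)[C@H]3OC(C)=O | intermediate
30 | CNP0197219.1 | CC(=O)OC[C@]12C[C@H](OC(C)=O)[C@H](O)C(C)(C)[C@]13C[C@@H]1[C@H]2[C@]1(C)[C@H]3OC(C)=O | target

**Step count and risks**

Total step count: 20. Longest linear sequence: 20 steps (from 1; compounds 7, 14 and 21 are bought).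

Steps most likely to fail:

1. Step 10. The hindered dienolate may take a proton from the triflate, which then loses triflic acid, or it may be alkylated on oxygen or from the wrong face of C9. The fallback sets out from 13 and returns at 18. LiN(iPr)2 and Me3SiCl should give the trimethylsilyl dienol ether F4. Iridium-catalysed allylic alkylation of F4 ([Ir(cod)Cl]2, a BINOL-derived phosphoramidite chosen to give the C10 arrangement of 16, methyl (E)-but-2-enyl carbonate, CsF, ZnF2, DME, 50 °C) should give the branched C9 but-3-en-2-yl enone F5, with C10 set by the catalyst and C9 by the C15 silyloxy shield. Cleavage of the vinyl group with OsO4 (cat.) and NaIO4 then gives the enone aldehyde 18 directly.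

2. Step 13. The ketyl may close with poor control of the carbinol configuration at C11, or the aldehyde may be reduced without ring closure. The fallback sets out from 18 and returns at 19. Addition of PhSeSiMe3 to the aldehyde (ZnI2 cat.) should give the O-trimethylsilyl selenoacetal F2. A tin hydride radical chain (Bu3SnH, AIBN, benzene, 80 °C) generates the α-silyloxy radical, which closes onto C6 with the bulky silyloxy group away from C5, to give the cyclised trimethylsilyl ether F3. K2CO3 in MeOH removes the trimethylsilyl group to give 19.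

3. Step 16. The carbene may undergo the 1,2-hydrogen shift from C7 to the C7=C8 alkene, or the hot sodium salt may transfer a silyl group to nitrogen before it fragments. The fallback sets out from 20 and returns at 25. N2H4·H2O in EtOH should give the C8 hydrazone F1. Oxidation with HgO (KOH cat.), as in the classical conversion of camphor hydrazone to tricyclene, forms the diazoalkane 24 under neutral conditions without sulfinate or strong base, and its loss of N2 gives 25 by the same insertion.

Further compounds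
F1 | step 16 | C8 hydrazone of ketone 20 | CC(C)(C)[Si](C)(C)O[C@@H](O3)[C@]12C[C@H]3[C@H](O[Si](C)(C)C(C)(C)C)C(C)(C)[C@]14CC(=NN)[C@H]2[C@H](C)[C@H]4O[Si](C)(C)C(C)(C)C
F2 | step 13 | O-trimethylsilyl phenylselenoacetal of aldehyde 18 | CC(C)(C)[Si](C)(C)O[C@@H](O3)[C@]12C[C@H]3[C@H](O[Si](C)(C)C(C)(C)C)C(C)(C)C1=CC(=O)[C@H]2[C@H](C)C(O[Si](C)(C)C)[Se]c4ccccc4
F3 | step 13 | C11 trimethylsilyl ether of 19 | CC(C)(C)[Si](C)(C)O[C@@H](O3)[C@]12C[C@H]3[C@H](O[Si](C)(C)C(C)(C)C)C(C)(C)[C@]14CC(=O)[C@H]2[C@H](C)[C@H]4O[Si](C)(C)C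
F4 | step 10 | trimethylsilyl dienol ether of 13 | CC(C)(C)[Si](C)(C)O[C@@H](O3)[C@]12C[C@H]3[C@H](O[Si](C)(C)C(C)(C)C)C(C)(C)C1=CC(O[Si](C)(C)C)=C2
F5 | step 10 | C9 but-3-en-2-yl enone | CC(C)(C)[Si](C)(C)O[C@@H](O3)[C@]12C[C@H]3[C@H](O[Si](C)(C)C(C)(C)C)C(C)(C)C1=CC(=O)[C@H]2[C@H](C)C=C
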